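A leftover opens the reckoning: at 12.0 h the earlier runs had turned on average 17.6% of their reagent charge into product, so 82.4% stayed unconverted, counting one reagent per product.

| flask | solid substrate | solid reagent | remark | time |
|---|---|---|---|---|
| green | 1.3 M | 0.70 M | run made earlier |  |
| grey | 1.3 M | 1.6 M | run made earlier |  |
| blue | 2.6 M | 1.04 M | run made earlier |  |
| flask | 1.3 M | 1.04 M |  | 12 h |

| green: time / h | green: product / % | grey: time / h | grey: product / % | blue: time / h | blue: product / % |
|---|---|---|---|---|---|
| 1.00 | 0.2 | 2.50 | 2.8 | 1.00 | 0.4 |
| 2.00 | 0.9 | 5.00 | 7.1 | 2.00 | 0.6 |
| 3.00 | 1.5 | 8.00 | 13.8 | 3.00 | 2.1 |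
| 6.00 | 3.5 | 10.0 | 16.2 | 6.00 | 3.9 |
| 12.0 | 9.8 | 12.0 | 20.5 | 12.0 | 7.2 |

(readings scatter by 0.5 percentage points)

- product at 12 h, in percent of the solid substrate charged
- the change that raises the amount of product at 12 h, in percent of the solid substrate charged most ("none" if none brings more than 2 percentage points) (Tuesday's / Wednesday's / Friday's / Saturday's / none)
- amount of product at 12 h, in percent of the solid substrate charged, after Wednesday's

- Tuesday's: doubling the dissolution coefficient of the solid reagent, all else as stated
- Wednesday's: doubling the dissolution coefficient of the solid substrate, all else as stated
- Friday's: doubling the solubility of the solid substrate, all else as stated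
- Saturday's: doubling the solubility of the solid reagent, all else as stated

- solid substrate, solid reagent is a solid; its amount is given per volume of the solution
- at the start none of the solid reagent is in solution
- at the start none of the solid substrate is in solution

Run by run that share reads 18.2%, 16.7% and 18.0%, although the charges differ. Dividing by the time gives the mean turnover rate w, the fraction of the reagent charge made into product per hour, averaged from the start to the reading 0.0147 h⁻¹. The curve is then replaced by a line: product in percent = w·t·c(solid reagent)/c(solid substrate).

The green curve starts flat and bends. Green gained 3.5% in its first 6.00 h, then 6.3 percentage points in the next 6.00 h. At 6.00 h the line gives the flask 7.05%. Scaled to the flask's charges, green reads 5.20% and blue 7.80%, so the line stands above their mean by 0.55 points. That gap is smaller than the 0.74 points by which a green reading so scaled scatters. At 12 h the line gives the flask 14.1%. In the flask, with 1.04 M of solid reagent against 1.3 M of solid substrate, the reagent is the limiting reagent, and at one reagent per product the level is 80.0%. The line crosses that level at 68.0 h, so the curve must part from the line before then. The line reads charges, so it gives nothing on the changes.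

The forecast gives 14% (12.5% to 15.5%), Saturday's as the best change and 15% (13% to 18%) after Wednesday's, from “a rate limited by dissolution of the solid reagent”.

The flask gives 14.3%, a mean rate of 0.0149 h⁻¹. Friday's gains most, 9.4 points, so the answer is Friday's; Wednesday's gives 16.7%.

    solid reagent ⇌ partner, rate k1*(cs1 - [partner]) while solid is left; crystals form when [partner] > cs1 (solubility = 1.20 M, k = 0.0563 min⁻¹)
    solid substrate ⇌ dissolved substrate, rate k2*(cs2 - [dissolved substrate]) while solid is left; crystals form when [dissolved substrate] > cs2 (solubility = 0.720 M, k = 0.00569 min⁻¹)
    partner ⇌ dormant form (K = 3.85, k = 0.0587 min⁻¹)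
    dissolved substrate + partner → product (k = 0.00259 M⁻¹ min⁻¹)

The flask is not at rest at 12 h: 35.2% of the substrate charge is still solid substrate. Left to 120 h, it reaches 70.0%, a further 56 points. The line would print 141% there, above the ceiling of 80.0%, and the mean rate by then is 0.00729 h⁻¹, half of w. The neighbour flask with 0.52 M of solid substrate stores 27.7% where the line gives 35.3%. At 120 h the flask still holds dissolved substrate, 30.0% of the substrate charge, beside partner 0.0266 M and dormant form 0.104 M, together 10.0% of the substrate charge.

The data come from a simulation for an exercise; the scatter is artificial.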